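**Two exits.** In a one-step world each L becomes D and then X, up to the G charged. Here L has a second exit, to Z, so the yield is a race. E stands near one to one with G, so we count one L per G charged.

| flask | G | E | remark | time |
|---|---|---|---|---|
| zeta | 11 mM | 1.05 equiv | run made earlier |  |
| beta | 5.5 mM | 1.05 equiv | run made earlier |  |
| delta | 8.2 mM | 1.05 equiv | run made earlier |  |
| elm | 11 mM | 1.05 equiv | everything together at the start | 2.0 d |
| maple | 11 mM | 1.05 equiv (fed, over 30 h) | all else is in the flask from the start; the feed brings no volume worth counting | 2.0 d |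
| oak | 11 mM (fed, over 30 h) | 1.05 equiv | all else is in the flask from the start; the feed brings no volume worth counting | 2.0 d |
| alder | 11 mM (in portions, 2, over 30 h) | 1.05 equiv | first portion at the start, last at 30 h | 2.0 d |

| run | time / h | X / % | D / % |
|---|---|---|---|
| zeta | 6.00 | 3.5 | 5.7 |
| zeta | 12.0 | 9.6 | 4.5 |
| zeta | 15.0 | 13.1 | 3.9 |
| zeta | 25.0 | 17.1 | 0.4 |
| zeta | 30.0 | 17.5 | 0 |
| beta | 6.00 | 2.2 | 3.2 |
| beta | 12.0 | 5.9 | 3.5 |
| beta | 15.0 | 7.8 | 3.2 |
| beta | 25.0 | 10.5 | 0.5 |
| beta | 30.0 | 11.7 | 0.8 |
| delta | 6.00 | 3.1 | 4.5 |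
| delta | 12.0 | 8.2 | 4.1 |
| delta | 15.0 | 9.1 | 2.7 |
| delta | 25.0 | 14.1 | 1.3 |
| delta | 30.0 | 14.5 | 0.6 |

(standard deviation of a reading: 0.5 percentage points)

- the earlier runs were read with a standard deviation of 0.5 percentage points
- steps under discussion: G <-> J; E -> L; J + L -> D; L -> Z; D -> X

- the flask that comes out highest in amount of X, in percent of the G charged, or "all alike" when all lie within 1.5 percentage points (elm / maple / oak / alder / all alike)
- X at the end, in percent of the G charged, elm
- X at the end, in percent of the G charged, maple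
- X at the end, in percent of the G charged, oak
- X at the end, in percent of the G charged, alder

**L's lifetime.** In zeta, D plus X reads 9.20% at 6.00 h and 17.5% at 30.0 h. One exponential through these two readings gives L a read lifetime τ of 8.04 h, shorter than the feed, which spans n = 3.73 lifetimes.

**Capture ratio.** Let Y be the final D plus X; D reads 0% in zeta at 30.0 h, so we count Y as X. Then ρ = Y/(1−Y), a selectivity factor, is L caught per L lost: 0.212 in zeta. We let ρ scale with cG, which gives 0.0193 mM⁻¹ for zeta.

**Hand chain.** Elm has zeta's charges, and in maple E is fed onto the full G, so we keep ρ and Y = 17.5% for both. In oak, L lives while G is fed, so on average it meets a share τ/tf of the charge, and ρ falls to 0.0569, Y = 5.38%. In alder, L meets half of G, and 2.40% of L should remain for the last portion, so Y = 9.59%.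

**Weak link.** That ratio rests on zeta. Beta gives 0.0260 mM⁻¹ and delta 0.0217 mM⁻¹, higher than zeta. So we carry the mean over these runs, the capture constant a, ρ per mM of G charged: 0.0223 mM⁻¹. At 11 mM, ρ = 0.245. Our reckoning gives elm and maple 19.7%, oak 6.18% and alder 10.9%, a tie at the top.

**The forecast.** It names maple at 20%, above elm at 17.5%, with oak 7% and alder 9%. Its ground for maple is “the total L exposure is unchanged, and J has time to replenish”. There it parts from our tie.

**The flasks.** The highest is maple at 21.4%, then elm 19.3%, alder 10.8% and oak 6.21%.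

    G ⇌ J (K = 0.480, k = 0.171 h⁻¹)
    E → L (k = 2.56 h⁻¹)
    J + L → D (k = 10.1 M⁻¹ h⁻¹)
    L → Z (k = 0.112 h⁻¹)
    D → X (k = 0.204 h⁻¹)

**Richer neighbour.** Maple leads elm by 2.1 percentage points, beyond the margin, where our reckoning has a tie. At 2.00 d, maple still holds L at 0.227 mM and D at 0.705%. Oak ends at 6.21% against our 6.18%. The neighbour is maple with 27 mM of G at the same equivalents. There a = 0.0223 mM⁻¹ gives ρ = 0.603 and Y = 37.6%. The neighbour ends with X at 37.4% and D at 0.909%.

The readings were computed from invented constants; the scatter is artificial.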